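(The constants stand for no real mixture; the rest is arithmetic.)

In a one-step world Q takes up Z and the Q.Z stays, but this flask adds a leak to L that acts on dissolved Q.Z, while the crystals D sit out of its reach.

Q 20 mM; J 5.2 mM (held); time 15 min

    Q + Z → Q.Z (k1 = 20 L mol⁻¹ s⁻¹)
    J ⇌ Z, rate k2*(csat - [Z]) (k2 = 0.0087 s⁻¹, csat = 5.2 mM)
    Q → G (k3 = 1.9 × 10⁻⁶ s⁻¹)
    D ⇌ Q.Z, rate k4*(cs4 - [Q.Z]) while solid is left; crystals form when [Q.Z] > cs4 (cs4 = 0.86 mM, k4 = 0.029 s⁻¹)
    Q.Z → L (k5 = 0.011 s⁻¹)

- the Q.Z and D together standing at 15 min, as a percentage of the Q charged
- concentration of Z in solution at 15 min, in percent of saturation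

- Q.Z is meant together with its D
- solid, in amounts per volume of the solution: D
- at the start none of Z is dissolved
- run time (flask): 15 min

With Q as charged, Z has a half-life of 1.7 s against Q, far shorter than its transfer time 115 s, so I take the passage of J into Z as the rate-limiting step, and it delivers the charge in 7.37 min. Dissolved Q.Z lives 25.0 s, shorter than that, so I treat it as settled: a fraction 0.275 of what is made leaks before reaching the crystals. The crystals then bleed away on a second clock, the drain time, which is the charge divided by the leak rate of a solution at its solubility, 35.2 min. By this reckoning the feed is over before the reading, so as a rough step I set the feed time aside and keep two times, the reading and the drain, with ratio 0.426. The standing fraction is one minus that ratio, times one minus the leaked fraction, so I commit to 41.6 %. Once the feed time of my reckoning has passed, I let Z refill at the transfer coefficient, which gives 98.1 %.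

The forecast says 43 %, slightly above mine, on the ground that the dissolved part “keeps draining to L, costing about 11 of the 20 mM by 15 min”, and for Z it says 98.5 %, also slightly above mine.

The flask gives 42.9 % and 97.4 %. With every passage between the phases made a thousand times as fast, it holds 57.4 %, and one minus the ratio of the two times is 57.4 %. The same flask charged with 5.0 mM of Q has a drain time of 8.81 min, shorter than the reading, and it holds 0.126 % at 15.0 min.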